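**Retrosynthetic overview**
1. The target is two 7,8,4'-trihydroxyflavan units joined C4–O–C4: unit 1 (2R,3R,4R; 2,3-cis-3,4-cis) and unit 2 (2S,3R,4R; 2,3-trans-3,4-cis). They differ only in the configuration at C2, so both can come from the two enantiomers of one flav-3-ene.
2. Last operations: O-debenzylation; inversion of C3 of unit 1 by oxidation to the flavan-3-one and reduction; the C4–O–C4 bond by SN2 opening at C4 of the unit 1 3,4-epoxide (trans to the aryl group) with the C4 alkoxide of the unit 2 cis-3,4-diol 3-benzyl ether (OsO4 dihydroxylation anti to the aryl group).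
3. Both flav-3-enes come from one racemic flavanone by transfer-hydrogenative kinetic resolution (reduced enantiomer to unit 1, recovered ketone to unit 2) and dehydration.
4. Key disconnection: ring C of the flavanone by a domino aldol/SNAr annulation of a 2-fluoroaryl methyl ketone with 4-(benzyloxy)benzaldehyde, forming C2–C3 and then O1–C8a. Enabling feature: in ring A the carbon that must carry O1 (C8a) is ortho to C4a, and C4a carries C4; as a ketone, C4 makes C3 an enolate carbon and activates the C8a–F bond toward the C2 alkoxide.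
5. Ring order: rings A and B are bought as arenes; ring C of both units is closed in step 3; the epoxide ring of unit 1 is temporary; the C4 carbonyl used in step 3 is removed as the flav-3-ene double bond.

Key step: step 3

Remark: flavan numbering is used throughout (O1, C2, C3, C4, C4a, C5 to C8, C8a; ring A = benzo ring, ring B = 2-aryl group, ring C = pyran ring).
Assumption: the (S,S)-TsDPEN catalyst is taken to give the (4S) carbinol from these flavanones, as it does from simple aryl ketones; if the sense is opposite, the (R,R) catalyst is used and nothing else changes.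

**Route**

Step 1
Reactants: 1 3-fluorobenzene-1,2-diol
Product: 2 1,2-bis(benzyloxy)-3-fluorobenzene
Conditions: BnBr (2.3 equiv), K2CO3, DMF, 60 °C
Reagents that add atoms: benzyl bromide BrCc1ccccc1
Why: Double Williamson etherification of the two phenols; benzyl ethers should survive every later basic, oxidative and hydride step and leave together at the end.

Step 2
Reactants: 2 1,2-bis(benzyloxy)-3-fluorobenzene
Product: 3 1-[3,4-bis(benzyloxy)-2-fluorophenyl]ethan-1-one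
Conditions: Ac2O (1.5 equiv), Bi(OTf)3 (5 mol %), MeNO2, 50 °C
Reagents that add atoms: acetic anhydride CC(=O)OC(C)=O
Why: Friedel–Crafts acylation should go para to the C1 benzyloxy group and ortho to fluorine (the C2 benzyloxy group is flanked on both sides, twisted out of conjugation and directs weakly), and the catalytic metal triflate spares the benzyl ethers.

Step 3
Reactants: 3 1-[3,4-bis(benzyloxy)-2-fluorophenyl]ethan-1-one; 4 4-(benzyloxy)benzaldehyde
Product: 7 rac-7,8-bis(benzyloxy)-2-[4-(benzyloxy)phenyl]chroman-4-one, via lithium enolate 5 (not isolated), via lithium aldolate 6 (not isolated)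
Conditions: LiN(SiMe3)2 (1.05 equiv), THF, −78 °C; 4 (1.0 equiv), −78 °C; then DMPU, −78 → 40 °C
Reagents that add atoms: none
Why: Proposed new method: LiN(SiMe3)2 turns methyl ketone 3 into lithium enolate 5, which adds to aldehyde 4 (aldol addition, C2–C3 bond) to give lithium aldolate 6; on warming with DMPU the C2 alkoxide of 6 attacks C8a, which bears fluoride ortho to the C4 carbonyl, to give a Meisenheimer adduct that expels LiF (addition–elimination SNAr, O1–C8a bond). The closest known reaction types are the base-induced SNAr ring closure of isolated β-hydroxy 2-fluoroaryl ketones to chroman-4-ones and the one-flask C-acylation/SNAr synthesis of chromones from 2-fluoroaryl ketones; the domino aldol/O-SNAr sequence on a fluoroarene carrying two alkoxy donors is what is proposed here. Ring C closes by 6-endo-trig attack of O1 on C8a, the β-carbon of the C8a=C4a–C4=O vinylogous acyl fluoride, followed by loss of fluoride. C2 is the only new stereocenter and is left uncontrolled on purpose, because the (2S) enantiomer is needed for unit 1 and the (2R) enantiomer for unit 2, so one racemic annulation supplies ring C of both halves. The step needs cyclization of aldolate 6 to win over E1cB dehydration to the 2-fluorochalcone, retro-aldol and aldol–Tishchenko esterification; one equivalent each of base and aldehyde, lithium as counterion (LiF formation as driving force) and the dipolar cosolvent are chosen for that, and the ortho acyl group should outweigh the deactivation by the two benzyloxy groups.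

Step 4
Reactants: 7 rac-7,8-bis(benzyloxy)-2-[4-(benzyloxy)phenyl]chroman-4-one
Product: 8 (2S,4S)-7,8-bis(benzyloxy)-2-[4-(benzyloxy)phenyl]chroman-4-ol; 9 (2R)-7,8-bis(benzyloxy)-2-[4-(benzyloxy)phenyl]chroman-4-one (the unreacted enantiomer; recovered)
Conditions: Cp*RhCl[(S,S)-TsDPEN] (1 mol %), HCO2H/Et3N (5:2), EtOAc, rt, stopped near half conversion
Reagents that add atoms: none
Why: Noyori-type asymmetric transfer hydrogenation run as a kinetic resolution of a racemic flavanone: the (S,S) catalyst should create the (4S) carbinol, which only the (2S) ketone can accept by the usual axial hydride delivery that gives the 2,4-cis alcohol 8, while the mismatched (2R) ketone is recovered as 9, and both are used.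

Step 5
Reactants: 8 (2S,4S)-7,8-bis(benzyloxy)-2-[4-(benzyloxy)phenyl]chroman-4-ol
Product: 11 (2S)-7,8-bis(benzyloxy)-2-[4-(benzyloxy)phenyl]-2H-chromene, via C4 methanesulfonate 10 (not isolated)
Conditions: MsCl, Et3N (4 equiv), CH2Cl2, −20 °C → rt, dark
Reagents that add atoms: none
Why: O-sulfonylation followed by amine-mediated E1-type loss of methanesulfonate from the benzylic position activated by the para C7 benzyloxy group; C2 is not involved and the basic medium should prevent acid-induced disproportionation of the flav-3-ene.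

Step 6
Reactants: 11 (2S)-7,8-bis(benzyloxy)-2-[4-(benzyloxy)phenyl]-2H-chromene
Product: 12 (2R,3S,4S)-7,8-bis(benzyloxy)-2-[4-(benzyloxy)phenyl]-3,4-epoxychromane
Conditions: DMDO (acetone solution), CH2Cl2, −40 → −20 °C; solvent removed cold, used at once
Reagents that add atoms: dimethyldioxirane CC1(C)OO1
Why: Concerted oxygen transfer to the electron-rich C3=C4 bond from the face anti to the C2 aryl group (substrate control) under neutral conditions, which the p-alkoxybenzylic epoxide needs.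

Step 7
Reactants: 9 (2R)-7,8-bis(benzyloxy)-2-[4-(benzyloxy)phenyl]chroman-4-one
Product: 13 (2R,4R)-7,8-bis(benzyloxy)-2-[4-(benzyloxy)phenyl]chroman-4-ol
Conditions: NaBH4, THF/MeOH, 0 °C
Reagents that add atoms: none
Why: Borohydride reduction (2,4-cis alcohol expected as the main isomer); the C4 configuration is erased in the next step, so only C2 matters.

Step 8
Reactants: 13 (2R,4R)-7,8-bis(benzyloxy)-2-[4-(benzyloxy)phenyl]chroman-4-ol
Product: 15 (2R)-7,8-bis(benzyloxy)-2-[4-(benzyloxy)phenyl]-2H-chromene, via C4 methanesulfonate 14 (not isolated)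
Conditions: MsCl, Et3N (4 equiv), CH2Cl2, −20 °C → rt, dark
Reagents that add atoms: none
Why: Same sulfonylation/elimination as step 5, giving the enantiomeric flav-3-ene.

Step 9
Reactants: 15 (2R)-7,8-bis(benzyloxy)-2-[4-(benzyloxy)phenyl]-2H-chromene
Product: 16 (2S,3R,4R)-7,8-bis(benzyloxy)-2-[4-(benzyloxy)phenyl]chromane-3,4-diol
Conditions: OsO4 (2 mol %), NMO, acetone/H2O (10:1), 0 °C → rt
Reagents that add atoms: osmium tetroxide O=[Os](=O)(=O)=O (catalytic oxygen carrier); N-methylmorpholine N-oxide C[N+]1([O-])CCOCC1; water O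
Why: Upjohn syn-dihydroxylation; [3+2] addition of OsO4 to the face anti to the C2 aryl group sets C3 and C4 together as the 2,3-trans-3,4-cis pattern of unit 2.

Step 10
Reactants: 16 (2S,3R,4R)-7,8-bis(benzyloxy)-2-[4-(benzyloxy)phenyl]chromane-3,4-diol
Product: 18 (2S,3R,4R)-3,7,8-tris(benzyloxy)-2-[4-(benzyloxy)phenyl]chroman-4-ol, via dibutylstannylene acetal 17 (not isolated)
Conditions: Bu2SnO, toluene, reflux (−H2O); then BnBr, Bu4NI, 80 °C
Reagents that add atoms: benzyl bromide BrCc1ccccc1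
Why: Stannylene-acetal-directed mono-alkylation of a cis-diol: the equatorial, non-benzylic O3 should be alkylated in preference to the pseudo-axial, peri-hindered O4, leaving the C4 hydroxyl free without touching a stereocenter.

Step 11
Reactants: 18 (2S,3R,4R)-3,7,8-tris(benzyloxy)-2-[4-(benzyloxy)phenyl]chroman-4-ol; 12 (2R,3S,4S)-7,8-bis(benzyloxy)-2-[4-(benzyloxy)phenyl]-3,4-epoxychromane
Product: 20 (2R,3S,4R)-7,8-bis(benzyloxy)-2-[4-(benzyloxy)phenyl]-4-{[(2S,3R,4R)-3,7,8-tris(benzyloxy)-2-[4-(benzyloxy)phenyl]chroman-4-yl]oxy}chroman-3-ol, via sodium C4 alkoxide 19 (not isolated)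
Conditions: 18, NaH, DMF, 0 °C; then 12 (0.9 equiv) in THF, 0 → 40 °C; then H2O
Reagents that add atoms: none
Why: Base-mediated epoxide alcoholysis: the C4 alkoxide 19 (C4–O bond and configuration of unit 2 retained) attacks the benzylic C4 of 12, activated by the para benzyloxy group, anti to the epoxide oxygen (SN2, inversion, trans-diaxial opening), which places the ether oxygen cis to the 2-aryl group of unit 1 and leaves the C3 hydroxyl trans; no acid is present, so neither benzylic C–O bond can ionize.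

Step 12
Reactants: 20 (the ether with the free C3 hydroxyl in unit 1)
Product: 21 (2R,4R)-7,8-bis(benzyloxy)-2-[4-(benzyloxy)phenyl]-4-{[(2S,3R,4R)-3,7,8-tris(benzyloxy)-2-[4-(benzyloxy)phenyl]chroman-4-yl]oxy}chroman-3-one
Conditions: Dess–Martin periodinane, pyridine, CH2Cl2, 0 °C → rt
Reagents that add atoms: none
Why: Buffered Dess–Martin oxidation of the only free hydroxyl; the flanking C2 aryl and C4 alkoxy groups are already 2,4-cis diequatorial, so the ketone has no drive to epimerize.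

Step 13
Reactants: 21 (the flavan-3-one)
Product: 22 (2R,3R,4R)-7,8-bis(benzyloxy)-2-[4-(benzyloxy)phenyl]-4-{[(2S,3R,4R)-3,7,8-tris(benzyloxy)-2-[4-(benzyloxy)phenyl]chroman-4-yl]oxy}chroman-3-ol
Conditions: LiBH(s-Bu)3 (L-Selectride), THF, −78 °C; then H2O
Reagents that add atoms: none
Why: The bulky hydride should attack the C3 ketone equatorially, as with 2-substituted cyclohexanones, giving the axial C3 hydroxyl cis to both equatorial neighbours (all-cis unit 1), the known way from 2,3-trans to 2,3-cis flavan-3-ols.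

Step 14
Reactants: 22 (the hepta-O-benzyl ether)
Product: 23 (2R,3R,4R)-2-(4-hydroxyphenyl)-4-{[(2S,3R,4R)-3,7,8-trihydroxy-2-(4-hydroxyphenyl)chroman-4-yl]oxy}chromane-3,7,8-triol (CNP0241481.1)
Conditions: H2 (1 atm), Pd(OH)2/C, EtOAc/MeOH, rt, stopped as soon as debenzylation is complete
Reagents that add atoms: none
Why: Neutral hydrogenolysis of six aryl benzyl ethers and one alkyl benzyl ether; the hindered bis-secondary C4–O–C4 ether and the ring C2–O1 bonds should react more slowly, and no stereocenter is touched.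

**Compound list**
1 | 3-fluorobenzene-1,2-diol | Oc1cccc(F)c1O | starting material
2 | 1,2-bis(benzyloxy)-3-fluorobenzene | Fc1cccc(OCc2ccccc2)c1OCc1ccccc1 | intermediate
3 | 1-[3,4-bis(benzyloxy)-2-fluorophenyl]ethan-1-one | CC(=O)c1ccc(OCc2ccccc2)c(OCc2ccccc2)c1F | intermediate
4 | 4-(benzyloxy)benzaldehyde | O=Cc1ccc(OCc2ccccc2)cc1 | starting material
5 | lithium 1-[3,4-bis(benzyloxy)-2-fluorophenyl]ethen-1-olate | [Li+].[O-]C(=C)c1ccc(OCc2ccccc2)c(OCc2ccccc2)c1F | intermediate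
6 | lithium 3-[3,4-bis(benzyloxy)-2-fluorophenyl]-1-[4-(benzyloxy)phenyl]-3-oxopropan-1-olate (racemic) | [Li+].[O-]C(CC(=O)c1ccc(OCc2ccccc2)c(OCc2ccccc2)c1F)c1ccc(OCc2ccccc2)cc1 | intermediate
7 | rac-7,8-bis(benzyloxy)-2-[4-(benzyloxy)phenyl]chroman-4-one | O=C1CC(c2ccc(OCc3ccccc3)cc2)Oc2c1ccc(OCc1ccccc1)c2OCc1ccccc1 | intermediate
8 | (2S,4S)-7,8-bis(benzyloxy)-2-[4-(benzyloxy)phenyl]chroman-4-ol | O[C@H]1C[C@@H](c2ccc(OCc3ccccc3)cc2)Oc2c1ccc(OCc1ccccc1)c2OCc1ccccc1 | intermediate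
9 | (2R)-7,8-bis(benzyloxy)-2-[4-(benzyloxy)phenyl]chroman-4-one | O=C1C[C@H](c2ccc(OCc3ccccc3)cc2)Oc2c1ccc(OCc1ccccc1)c2OCc1ccccc1 | intermediate
10 | (2S,4S)-7,8-bis(benzyloxy)-2-[4-(benzyloxy)phenyl]chroman-4-yl methanesulfonate | CS(=O)(=O)O[C@H]1C[C@@H](c2ccc(OCc3ccccc3)cc2)Oc2c1ccc(OCc1ccccc1)c2OCc1ccccc1 | intermediate
11 | (2S)-7,8-bis(benzyloxy)-2-[4-(benzyloxy)phenyl]-2H-chromene | C1=Cc2ccc(OCc3ccccc3)c(OCc3ccccc3)c2O[C@@H]1c1ccc(OCc2ccccc2)cc1 | intermediate
12 | (2R,3S,4S)-7,8-bis(benzyloxy)-2-[4-(benzyloxy)phenyl]-3,4-epoxychromane (epoxide oxygen trans to the 2-aryl group) | C(c1ccccc1)Oc1ccc(cc1)[C@H]1Oc2c(ccc(OCc3ccccc3)c2OCc2ccccc2)[C@@H]2O[C@H]12 | intermediate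
13 | (2R,4R)-7,8-bis(benzyloxy)-2-[4-(benzyloxy)phenyl]chroman-4-ol | O[C@@H]1C[C@H](c2ccc(OCc3ccccc3)cc2)Oc2c1ccc(OCc1ccccc1)c2OCc1ccccc1 | intermediate
14 | (2R,4R)-7,8-bis(benzyloxy)-2-[4-(benzyloxy)phenyl]chroman-4-yl methanesulfonate | CS(=O)(=O)O[C@@H]1C[C@H](c2ccc(OCc3ccccc3)cc2)Oc2c1ccc(OCc1ccccc1)c2OCc1ccccc1 | intermediate
15 | (2R)-7,8-bis(benzyloxy)-2-[4-(benzyloxy)phenyl]-2H-chromene | C1=Cc2ccc(OCc3ccccc3)c(OCc3ccccc3)c2O[C@H]1c1ccc(OCc2ccccc2)cc1 | intermediate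
16 | (2S,3R,4R)-7,8-bis(benzyloxy)-2-[4-(benzyloxy)phenyl]chromane-3,4-diol | O[C@@H]1c2ccc(OCc3ccccc3)c(OCc3ccccc3)c2O[C@@H](c2ccc(OCc3ccccc3)cc2)[C@@H]1O | intermediate
17 | O3,O4-dibutylstannylene acetal of 16 (2,2-dibutyl-1,3,2-dioxastannolane, configuration as in 16) | CCCC[Sn]1(CCCC)O[C@@H]2c3ccc(OCc4ccccc4)c(OCc4ccccc4)c3O[C@@H](c3ccc(OCc4ccccc4)cc3)[C@@H]2O1 | intermediate
18 | (2S,3R,4R)-3,7,8-tris(benzyloxy)-2-[4-(benzyloxy)phenyl]chroman-4-ol | O[C@@H]1c2ccc(OCc3ccccc3)c(OCc3ccccc3)c2O[C@@H](c2ccc(OCc3ccccc3)cc2)[C@@H]1OCc1ccccc1 | intermediate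
19 | sodium (2S,3R,4R)-3,7,8-tris(benzyloxy)-2-[4-(benzyloxy)phenyl]chroman-4-olate | [Na+].[O-][C@@H]1c2ccc(OCc3ccccc3)c(OCc3ccccc3)c2O[C@@H](c2ccc(OCc3ccccc3)cc2)[C@@H]1OCc1ccccc1 | intermediate
20 | (2R,3S,4R)-7,8-bis(benzyloxy)-2-[4-(benzyloxy)phenyl]-4-{[(2S,3R,4R)-3,7,8-tris(benzyloxy)-2-[4-(benzyloxy)phenyl]chroman-4-yl]oxy}chroman-3-ol | C(c1ccccc1)Oc1ccc([C@H]2Oc3c(ccc(OCc4ccccc4)c3OCc3ccccc3)[C@@H](O[C@@H]3c4ccc(OCc5ccccc5)c(OCc5ccccc5)c4O[C@@H](c4ccc(OCc5ccccc5)cc4)[C@@H]3OCc3ccccc3)[C@@H]2O)cc1 | intermediate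
21 | (2R,4R)-7,8-bis(benzyloxy)-2-[4-(benzyloxy)phenyl]-4-{[(2S,3R,4R)-3,7,8-tris(benzyloxy)-2-[4-(benzyloxy)phenyl]chroman-4-yl]oxy}chroman-3-one | C(c1ccccc1)Oc1ccc([C@H]2Oc3c(ccc(OCc4ccccc4)c3OCc3ccccc3)[C@@H](O[C@@H]3c4ccc(OCc5ccccc5)c(OCc5ccccc5)c4O[C@@H](c4ccc(OCc5ccccc5)cc4)[C@@H]3OCc3ccccc3)C2=O)cc1 | intermediate
22 | (2R,3R,4R)-7,8-bis(benzyloxy)-2-[4-(benzyloxy)phenyl]-4-{[(2S,3R,4R)-3,7,8-tris(benzyloxy)-2-[4-(benzyloxy)phenyl]chroman-4-yl]oxy}chroman-3-ol | C(c1ccccc1)Oc1ccc([C@H]2Oc3c(ccc(OCc4ccccc4)c3OCc3ccccc3)[C@@H](O[C@@H]3c4ccc(OCc5ccccc5)c(OCc5ccccc5)c4O[C@@H](c4ccc(OCc5ccccc5)cc4)[C@@H]3OCc3ccccc3)[C@H]2O)cc1 | intermediate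
23 | (2R,3R,4R)-2-(4-hydroxyphenyl)-4-{[(2S,3R,4R)-3,7,8-trihydroxy-2-(4-hydroxyphenyl)chroman-4-yl]oxy}chromane-3,7,8-triol | Oc1ccc([C@H]2Oc3c(ccc(O)c3O)[C@@H](O[C@@H]3c4ccc(O)c(O)c4O[C@@H](c4ccc(O)cc4)[C@@H]3O)[C@H]2O)cc1 | target

**Step count and risks**
Total steps: 14. Longest linear sequence: 12 steps (steps 1–4, 7–14).

Most likely to fail, step 3: aldolate 6 may lose water by E1cB, or revert by retro-aldol, faster than its oxygen adds to the donor-rich fluoroarene. The fallback sets out from 3 and 4 and uses known chemistry. Claisen–Schmidt condensation (NaOH, EtOH/H2O, rt) should give (E)-1-[3,4-bis(benzyloxy)-2-fluorophenyl]-3-[4-(benzyloxy)phenyl]prop-2-en-1-one F1. SNAr at the fluoride ortho to the enone carbonyl with the hydroxide equivalent 2-(methylsulfonyl)ethanol (NaH, DMF, 0 °C → rt) should give the aryl ether (E)-1-[3,4-bis(benzyloxy)-2-(2-methanesulfonylethoxy)phenyl]-3-[4-(benzyloxy)phenyl]prop-2-en-1-one F2, not isolated, which loses methyl vinyl sulfone in the same flask to give (E)-1-[3,4-bis(benzyloxy)-2-hydroxyphenyl]-3-[4-(benzyloxy)phenyl]prop-2-en-1-one F3. NaOAc in refluxing EtOH then closes ring C by oxa-Michael addition, and the route is rejoined at 7.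

Step 11: the hindered secondary alkoxide 19 may be too slow, so that epoxide 12 is lost first by base-induced isomerization (C2–H abstraction) or by ionization during handling.

Step 14: the C4–O–C4 ether may be lost by benzylic hydrogenolysis while the slow alkyl benzyl ether on O3 of unit 2 is still being cleaved. The fallback sets out from 16 and replaces that one benzyl group by an oxidatively removable one. Through stannylene 17, alkylation with 2-(bromomethyl)naphthalene (Bu4NI, 80 °C) should give (2S,3R,4R)-7,8-bis(benzyloxy)-2-[4-(benzyloxy)phenyl]-3-(naphthalen-2-ylmethoxy)chroman-4-ol F4. Its sodium alkoxide, sodium (2S,3R,4R)-7,8-bis(benzyloxy)-2-[4-(benzyloxy)phenyl]-3-(naphthalen-2-ylmethoxy)chroman-4-olate F5, not isolated, opens epoxide 12 as in step 11 to the 3-O-(2-naphthylmethyl) analogue of 20 F6. Oxidation as in step 12 gives the 3-O-(2-naphthylmethyl) analogue of 21 F7, and reduction as in step 13 the 3-O-(2-naphthylmethyl) analogue of 22 F8. DDQ (CH2Cl2/pH 7 buffer, 0 °C) removes the naphthylmethyl group to give (2R,3R,4R)-7,8-bis(benzyloxy)-2-[4-(benzyloxy)phenyl]-4-{[(2S,3R,4R)-7,8-bis(benzyloxy)-2-[4-(benzyloxy)phenyl]-3-hydroxychroman-4-yl]oxy}chroman-3-ol F9. A brief hydrogenolysis of the six aryl benzyl ethers only (H2, Pd/C, EtOAc/MeOH) rejoins the route at 23.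

Further compounds
F1 | step 3 | (E)-1-[3,4-bis(benzyloxy)-2-fluorophenyl]-3-[4-(benzyloxy)phenyl]prop-2-en-1-one | O=C(/C=C/c1ccc(OCc2ccccc2)cc1)c1ccc(OCc2ccccc2)c(OCc2ccccc2)c1F
F2 | step 3 | (E)-1-[3,4-bis(benzyloxy)-2-(2-methanesulfonylethoxy)phenyl]-3-[4-(benzyloxy)phenyl]prop-2-en-1-one | O=C(/C=C/c1ccc(OCc2ccccc2)cc1)c1ccc(OCc2ccccc2)c(OCc2ccccc2)c1OCCS(C)(=O)=O
F3 | step 3 | (E)-1-[3,4-bis(benzyloxy)-2-hydroxyphenyl]-3-[4-(benzyloxy)phenyl]prop-2-en-1-one | O=C(/C=C/c1ccc(OCc2ccccc2)cc1)c1ccc(OCc2ccccc2)c(OCc2ccccc2)c1O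
F4 | step 14 | (2S,3R,4R)-7,8-bis(benzyloxy)-2-[4-(benzyloxy)phenyl]-3-(naphthalen-2-ylmethoxy)chroman-4-ol | O[C@@H]1c2ccc(OCc3ccccc3)c(OCc3ccccc3)c2O[C@@H](c2ccc(OCc3ccccc3)cc2)[C@@H]1OCc1ccc2ccccc2c1
F5 | step 14 | sodium (2S,3R,4R)-7,8-bis(benzyloxy)-2-[4-(benzyloxy)phenyl]-3-(naphthalen-2-ylmethoxy)chroman-4-olate | [Na+].[O-][C@@H]1c2ccc(OCc3ccccc3)c(OCc3ccccc3)c2O[C@@H](c2ccc(OCc3ccccc3)cc2)[C@@H]1OCc1ccc2ccccc2c1
F6 | step 14 | (2R,3S,4R)-7,8-bis(benzyloxy)-2-[4-(benzyloxy)phenyl]-4-{[(2S,3R,4R)-7,8-bis(benzyloxy)-2-[4-(benzyloxy)phenyl]-3-(naphthalen-2-ylmethoxy)chroman-4-yl]oxy}chroman-3-ol | C(c1ccccc1)Oc1ccc([C@H]2Oc3c(ccc(OCc4ccccc4)c3OCc3ccccc3)[C@@H](O[C@@H]3c4ccc(OCc5ccccc5)c(OCc5ccccc5)c4O[C@@H](c4ccc(OCc5ccccc5)cc4)[C@@H]3OCc3ccc4ccccc4c3)[C@@H]2O)cc1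
F7 | step 14 | (2R,4R)-7,8-bis(benzyloxy)-2-[4-(benzyloxy)phenyl]-4-{[(2S,3R,4R)-7,8-bis(benzyloxy)-2-[4-(benzyloxy)phenyl]-3-(naphthalen-2-ylmethoxy)chroman-4-yl]oxy}chroman-3-one | C(c1ccccc1)Oc1ccc([C@H]2Oc3c(ccc(OCc4ccccc4)c3OCc3ccccc3)[C@@H](O[C@@H]3c4ccc(OCc5ccccc5)c(OCc5ccccc5)c4O[C@@H](c4ccc(OCc5ccccc5)cc4)[C@@H]3OCc3ccc4ccccc4c3)C2=O)cc1
F8 | step 14 | (2R,3R,4R)-7,8-bis(benzyloxy)-2-[4-(benzyloxy)phenyl]-4-{[(2S,3R,4R)-7,8-bis(benzyloxy)-2-[4-(benzyloxy)phenyl]-3-(naphthalen-2-ylmethoxy)chroman-4-yl]oxy}chroman-3-ol | C(c1ccccc1)Oc1ccc([C@H]2Oc3c(ccc(OCc4ccccc4)c3OCc3ccccc3)[C@@H](O[C@@H]3c4ccc(OCc5ccccc5)c(OCc5ccccc5)c4O[C@@H](c4ccc(OCc5ccccc5)cc4)[C@@H]3OCc3ccc4ccccc4c3)[C@H]2O)cc1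
F9 | step 14 | (2R,3R,4R)-7,8-bis(benzyloxy)-2-[4-(benzyloxy)phenyl]-4-{[(2S,3R,4R)-7,8-bis(benzyloxy)-2-[4-(benzyloxy)phenyl]-3-hydroxychroman-4-yl]oxy}chroman-3-ol | C(c1ccccc1)Oc1ccc([C@H]2Oc3c(ccc(OCc4ccccc4)c3OCc3ccccc3)[C@@H](O[C@@H]3c4ccc(OCc5ccccc5)c(OCc5ccccc5)c4O[C@@H](c4ccc(OCc5ccccc5)cc4)[C@@H]3O)[C@H]2O)cc1
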